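**Assumption:** natural (2S)-liquiritigenin (3, licorice flavanone; ee to be confirmed by chiral HPLC before use) and deoxybenzoin 1 are purchased. TBS = tert-butyldimethylsilyl.

## Retrosynthetic overview

1. Target 11 ⇐ global desilylation of 10 ⇐ α-methylenation of the deoxybenzoin CH2 of 7.
2. Dihydrofuran ring (O1–C2) of 7 ⇐ photochemical ring transposition of 3-aryl-flavanone 6: the pyranone ring opens and the furan ring closes.
3. C3–C3a bond of 6 ⇐ visible-light photoredox coupling of 3-bromoflavanone 5 with the symmetric acylphloroglucinol 2.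
4. 5 ⇐ (2S)-liquiritigenin 3, whose C2 directs C3, which in turn re-sets C2; 2 ⇐ commercial deoxybenzoin 1.
5. Ring order: the chromanone ring is bought, the dihydrobenzofuran ring is made in step 4, and no other ring is formed.

## Route

**Step 1**
Reactants: 1 2-(4-hydroxyphenyl)-1-(2,4,6-trihydroxyphenyl)ethan-1-one
Product: 2 1-[4-(TBSO)-2,6-dihydroxyphenyl]-2-[4-(TBSO)phenyl]ethan-1-one
Conditions: TBSCl (2.1 equiv), imidazole, DMF, 0 °C
Reagents that add atoms: tert-butyldimethylsilyl chloride, CC(C)(C)[Si](C)(C)Cl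
Why: Selective O-silylation — the acidic 4-OH para to the ketone and the remote phenol react first, while the two ortho-OH groups (chelated to the C=O and hindered) stay free; this keeps 2 symmetric and leaves only acyl-flanked OH groups for the later ring closure, and no stereocentre is involved.

**Step 2**
Reactants: 3 (2S)-liquiritigenin
Product: 5 (2R,3R)-3-bromo-7-(TBSO)-2-[4-(TBSO)phenyl]chroman-4-one, via silyl enol ether 4 (not isolated)
Conditions: TBSOTf (3.3 equiv), Et3N, CH2Cl2, −78 → 0 °C; then NBS, THF, −78 °C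
Reagents that add atoms: tert-butyldimethylsilyl triflate, CC(C)(C)[Si](C)(C)OS(=O)(=O)C(F)(F)F; N-bromosuccinimide, O=C1CCC(=O)N1Br
Why: Soft enolisation (silyl triflate/amine) gives the enol silane without a free enolate, so the pyranone cannot open by E1cB and the purchased C2 centre is untouched; NBS bromination of the silyl enol ether anti to the C2 aryl gives the 2,3-trans α-bromo ketone (the C3–Br configuration is immaterial because it becomes a radical next).

**Step 3**
Reactants: 5 (2R,3R)-3-bromo-7-(TBSO)-2-[4-(TBSO)phenyl]chroman-4-one; 2 1-[4-(TBSO)-2,6-dihydroxyphenyl]-2-[4-(TBSO)phenyl]ethan-1-one (2.5 equiv, excess recovered)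
Product: 6 (2S,3R)-3-{2,4-dihydroxy-6-(TBSO)-3-[(4-TBSO-phenyl)acetyl]phenyl}-7-(TBSO)-2-[4-(TBSO)phenyl]chroman-4-one (2,3-trans)
Conditions: fac-Ir(ppy)3 (1 mol%), 2,6-lutidine, MeCN (degassed), 450 nm LEDs, rt
Reagents that add atoms: none
Why: Photoredox homolytic aromatic substitution (oxidative quenching) — Ir(III)* reduces the α-bromo ketone, the electrophilic C3 α-keto radical adds to the electron-rich ring of 2 at C3 (equivalent to C5) and Ir(IV) re-aromatises; the new C3 centre is set trans to the C2 aryl by anti attack and by the thermodynamic preference of the epimerisable α-carbon, so it is controlled by the purchased C2 centre.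

**Step 4**
Reactants: 6 (2S,3R)-3-aryl-flavanone from step 3
Product: 7 1-[(2R,3R)-6-hydroxy-3-(2-hydroxy-4-TBSO-benzoyl)-4-(TBSO)-2-(4-TBSO-phenyl)-2,3-dihydro-1-benzofuran-7-yl]-2-(4-TBSO-phenyl)ethan-1-one
Conditions: hν (310 nm), HFIP/CH2Cl2 1:4 (degassed), 10 °C
Reagents that add atoms: none
Why: Proposed new method: an ESIPT-gated photochemical ring transposition — of the three aryl ketones in 6 only the chromanone carbonyl lacks an ortho-OH and is photoactive, so its excited state cleaves the C2–O1 bond as in the known photo-opening of flavanones to 2'-hydroxychalcones; the phenoxyl/benzyl biradical collapses by electron transfer to an o-acylphenoxide/p-silyloxybenzyl cation pair (stabilised by HFIP), and the only free OH next to C3 (the one ortho to the acyl group) traps the cation in a five-membered closure anti to the C3 aroyl group, so C3 re-sets C2 as R with net inversion; both ketones of 7 are then chelated and photostable, which makes the process one-directional; the closest known reaction types are the flavanone → 2'-hydroxychalcone photoisomerisation and the capture of quinone-methide-type benzylic cations by ortho-phenols to give trans-2-aryl-2,3-dihydrobenzofurans.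

**Step 5**
Reactants: 7 dihydrobenzofuran deoxybenzoin from step 4
Product: 10 hexa-O-TBS ether of the target, via heptasilyl enol ether 8 (not isolated), via Mannich base 9 (not isolated)
Conditions: TBSOTf (3.5 equiv), Et3N, CH2Cl2, −40 → 0 °C; then CH2=NMe2+ I−, rt; then SiO2, 35 °C
Reagents that add atoms: tert-butyldimethylsilyl triflate, CC(C)(C)[Si](C)(C)OS(=O)(=O)C(F)(F)F; N,N-dimethylmethyleneiminium iodide (Eschenmoser's salt), C=[N+](C)C.[I-]
Why: Silylation of the two chelated phenols and soft enolisation of the benzylic CH2 ketone, then Mannich reaction of the enol silane and E1cB loss of Me2NH from the α-aryl β-amino ketone (Danishefsky-type α-methylenation); with C6–O silylated the new enone cannot close to an isoflavanone and the ring C5–H is not aminomethylated, and C2/C3 are safe because retro-oxa-Michael opening of the dihydrofuran would be a disfavoured 5-endo process.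

**Step 6**
Reactants: 10 hexa-O-TBS ether of the target
Product: 11 CNP0162111.1, 1-[(2R,3R)-3-(2,4-dihydroxybenzoyl)-4,6-dihydroxy-2-(4-hydroxyphenyl)-2,3-dihydro-1-benzofuran-7-yl]-2-(4-hydroxyphenyl)prop-2-en-1-one
Conditions: TBAF/AcOH (1:1, 7 equiv), THF, 0 °C; pH 5 work-up
Reagents that add atoms: none
Why: Fluoride cleavage of aryl silyl ethers, buffered with acetic acid so that no phenoxide forms (this avoids oxa-Michael closure of the C6–OH onto the methylene ketone and base-mediated epimerisation); the stereocentres are not touched.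

## Compound list

1 | 2-(4-hydroxyphenyl)-1-(2,4,6-trihydroxyphenyl)ethan-1-one | O=C(Cc1ccc(O)cc1)c1c(O)cc(O)cc1O | starting material
2 | 1-[4-(TBSO)-2,6-dihydroxyphenyl]-2-[4-(TBSO)phenyl]ethan-1-one | O=C(Cc1ccc(O[Si](C)(C)C(C)(C)C)cc1)c1c(O)cc(O[Si](C)(C)C(C)(C)C)cc1O | intermediate
3 | (2S)-liquiritigenin, (2S)-7-hydroxy-2-(4-hydroxyphenyl)chroman-4-one | O=C1C[C@@H](c2ccc(O)cc2)Oc2cc(O)ccc12 | starting material
4 | (2S)-4,7-bis(TBSO)-2-[4-(TBSO)phenyl]-2H-chromene (silyl enol ether) | CC(C)(C)[Si](C)(C)OC1=C[C@@H](c2ccc(O[Si](C)(C)C(C)(C)C)cc2)Oc2cc(O[Si](C)(C)C(C)(C)C)ccc12 | intermediate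
5 | (2R,3R)-3-bromo-7-(TBSO)-2-[4-(TBSO)phenyl]chroman-4-one (2,3-trans) | O=C1[C@H](Br)[C@@H](c2ccc(O[Si](C)(C)C(C)(C)C)cc2)Oc2cc(O[Si](C)(C)C(C)(C)C)ccc12 | intermediate
6 | (2S,3R)-3-{2,4-dihydroxy-6-(TBSO)-3-[(4-TBSO-phenyl)acetyl]phenyl}-7-(TBSO)-2-[4-(TBSO)phenyl]chroman-4-one (2,3-trans) | O=C1[C@H](c2c(O)c(C(=O)Cc3ccc(O[Si](C)(C)C(C)(C)C)cc3)c(O)cc2O[Si](C)(C)C(C)(C)C)[C@@H](c2ccc(O[Si](C)(C)C(C)(C)C)cc2)Oc2cc(O[Si](C)(C)C(C)(C)C)ccc12 | intermediate
7 | 1-[(2R,3R)-6-hydroxy-3-(2-hydroxy-4-TBSO-benzoyl)-4-(TBSO)-2-(4-TBSO-phenyl)-2,3-dihydro-1-benzofuran-7-yl]-2-(4-TBSO-phenyl)ethan-1-one (2,3-trans) | O=C(Cc1ccc(O[Si](C)(C)C(C)(C)C)cc1)c1c(O)cc(O[Si](C)(C)C(C)(C)C)c2c1O[C@@H](c1ccc(O[Si](C)(C)C(C)(C)C)cc1)[C@@H]2C(=O)c1ccc(O[Si](C)(C)C(C)(C)C)cc1O | intermediate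
8 | heptasilyl compound: 7 with both remaining phenols silylated and the benzyl ketone as its (Z)-TBS enol ether (geometry inconsequential) | CC(C)(C)[Si](C)(C)O/C(=C\c1ccc(O[Si](C)(C)C(C)(C)C)cc1)c1c(O[Si](C)(C)C(C)(C)C)cc(O[Si](C)(C)C(C)(C)C)c2c1O[C@@H](c1ccc(O[Si](C)(C)C(C)(C)C)cc1)[C@@H]2C(=O)c1ccc(O[Si](C)(C)C(C)(C)C)cc1O[Si](C)(C)C(C)(C)C | intermediate
9 | Mannich base: hexa-O-TBS 3-(dimethylamino)-2-aryl-propanoyl compound (epimers at the side-chain carbon) | CN(C)CC(c1ccc(O[Si](C)(C)C(C)(C)C)cc1)C(=O)c1c(O[Si](C)(C)C(C)(C)C)cc(O[Si](C)(C)C(C)(C)C)c2c1O[C@@H](c1ccc(O[Si](C)(C)C(C)(C)C)cc1)[C@@H]2C(=O)c1ccc(O[Si](C)(C)C(C)(C)C)cc1O[Si](C)(C)C(C)(C)C | intermediate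
10 | hexa-O-TBS ether of the target (2-arylprop-2-en-1-one in place) | C=C(C(=O)c1c(O[Si](C)(C)C(C)(C)C)cc(O[Si](C)(C)C(C)(C)C)c2c1O[C@@H](c1ccc(O[Si](C)(C)C(C)(C)C)cc1)[C@@H]2C(=O)c1ccc(O[Si](C)(C)C(C)(C)C)cc1O[Si](C)(C)C(C)(C)C)c1ccc(O[Si](C)(C)C(C)(C)C)cc1 | intermediate
11 | CNP0162111.1, 1-[(2R,3R)-3-(2,4-dihydroxybenzoyl)-4,6-dihydroxy-2-(4-hydroxyphenyl)-2,3-dihydro-1-benzofuran-7-yl]-2-(4-hydroxyphenyl)prop-2-en-1-one | C=C(C(=O)c1c(O)cc(O)c2c1O[C@@H](c1ccc(O)cc1)[C@@H]2C(=O)c1ccc(O)cc1O)c1ccc(O)cc1 | target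

## Step count and risks

Total steps: 6. Longest linear sequence: 5 (3 → 5 → 6 → 7 → 10 → 11; the branch 1 → 2 joins in step 3).

**Step 4 (proposed new photochemical ring transposition).** The risks are a competing hydrogen shift in the ring-opened intermediate to the achiral α-aryl chalcone, which would erode ee, and a low quantum yield because the chelated ketones act as internal filters. The fallback leaves photochemistry for ground-state ionic chemistry under thermodynamic control. It sets out from 6 and comes back at 7. Compound 6 is treated with catalytic camphorsulfonic acid in HFIP at 25–40 °C, so that acid-catalysed C2–O ionisation of the flavanone (the known flavanone/chalcone manifold) gives the p-silyloxybenzyl cation, which the neighbouring phenol captures (the standard benzylic-cation/phenol closure to trans-2-aryl-dihydrobenzofurans). The equilibrium is pulled to 7 by the additional chelated hydroxy-ketone. This fallback makes no new compound, F0.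

**Step 3 (photoredox C3–aryl coupling).** The radical and the arene are both hindered, and hydrodebromination (by hydrogen transfer from the phenol) or loss of HBr to the flavone can compete. The fallback reverses the roles of the partners, using the known photoredox α-arylation of enol silanes by aryl radicals. It sets out from 2 and from silyl enol ether 4 (isolated by leaving out NBS in step 2) and comes back at 6. Compound 2 is mono-iodinated with NIS in MeCN at 0 °C to 1-[4-(TBSO)-2,6-dihydroxy-3-iodophenyl]-2-[4-(TBSO)phenyl]ethan-1-one F1. F1 and 4 are then irradiated at 390 nm with 10-phenylphenothiazine and 2,6-lutidine; the aryl radical adds to C3 of 4 anti to the C2 aryl, and oxidation and loss of the silyl group give 6.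

**Step 6 (final desilylation).** The free target carries a phenol next to the methylene ketone and can close to the isomeric isoflavanone if any phenoxide forms. The fallback unmasks the phenols before the enone exists and forms the enone last by a neutral elimination. It sets out from Mannich base 9 (intercepted as its hydrochloride by acidic work-up in step 5) and comes back at 11. Compound 9 is desilylated with HF·pyridine in THF to the hexaphenol Mannich base F2, kept as its ammonium salt so that it cannot eliminate. F2 is oxidised with mCPBA at −20 °C to the N-oxide F3, which undergoes Cope elimination on warming to room temperature in the weakly acidic medium to give 11.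

## Further compounds

F1 | step 3 | 1-[4-(TBSO)-2,6-dihydroxy-3-iodophenyl]-2-[4-(TBSO)phenyl]ethan-1-one | O=C(Cc1ccc(O[Si](C)(C)C(C)(C)C)cc1)c1c(O)cc(O[Si](C)(C)C(C)(C)C)c(I)c1O
F0 | step 4 | none | none
F2 | step 6 | hexaphenol Mannich base, 3-(dimethylamino)-2-(4-hydroxyphenyl)propanoyl analogue of the target (side-chain epimers) | CN(C)CC(c1ccc(O)cc1)C(=O)c1c(O)cc(O)c2c1O[C@@H](c1ccc(O)cc1)[C@@H]2C(=O)c1ccc(O)cc1O
F3 | step 6 | N-oxide of F2 | C[N+](C)([O-])CC(c1ccc(O)cc1)C(=O)c1c(O)cc(O)c2c1O[C@@H](c1ccc(O)cc1)[C@@H]2C(=O)c1ccc(O)cc1O
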